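**Plan**

- Retrosynthetic cuts, in order: the acid-labile acetonide and tert-butyl groups; the aryl acetates and the ester bond between ring-B O-3 and the enol-ether carboxyl carbon (an aryl lactone); the ring-B C-1–vinyl C–C bond of the caffeoyl unit (Heck) and, in the side branch, the acrylate–danshensu ester C–O bond; the ring-B C-3–O bond, by removing the oxygen between C-3 and the carboxyl carbon; finally the arylidene C=C.
- Enabling feature: on ring B (the central trisubstituted benzene ring), O-4, the arylidene alpha carbon and the carboxyl carbon are the O-1–C-2–C-3 chain of a (Z)-aurone. The target differs from that aurone only by one oxygen lying between the carbonyl carbon and ring-B C-3 (C-3a of the benzofuranone).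
- Forward order: the five-membered ring is bought as 5-bromobenzofuran-3(2H)-one; condensation installs the arylidene, oxygen insertion enlarges the ring to the six-membered lactone, the Heck reaction joins the danshensu acrylate, hydroxide opens the lactone, and acid unmasks the rest.
- Stereochemistry: the single stereocentre is that of commercial (R)-danshensu and no bond to it is ever broken; the Z enol ether is the thermodynamic aurone geometry; the E cinnamate comes from the Heck reaction.

Key step: step 3

Assumption: the ring expansion is run on the aryl bromide, before the cross-coupling, with the arylidene catechol as its diacetate, so that the peracid meets no electron-rich arene and no acid-labile group; (R)-danshensu is taken as the commercial free acid.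

**Route**

Step 1
Reactants: 1 5-bromobenzofuran-3(2H)-one; 2 3,4-dihydroxybenzaldehyde
Product: 3 (Z)-5-bromo-2-(3,4-dihydroxybenzylidene)benzofuran-3(2H)-one
Conditions: conc. HCl (cat.), AcOH, rt to 50 °C
Reagents that add atoms: none
Why: Acid-catalysed aldol (Claisen–Schmidt-type) condensation of the C-2 methylene with the aldehyde, standard for hydroxylated aurones; dehydration is irreversible and the product should settle in the thermodynamically favoured Z geometry (aryl syn to O-1), which is the enol ether geometry of the target.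

Step 2
Reactants: 3 (Z)-5-bromo-2-(3,4-dihydroxybenzylidene)benzofuran-3(2H)-one
Product: 4 (Z)-5-bromo-2-(3,4-diacetoxybenzylidene)benzofuran-3(2H)-one
Conditions: Ac2O, pyridine, DMAP (cat.), CH2Cl2, 0 °C to rt
Reagents that add atoms: acetic anhydride, CC(=O)OC(C)=O
Why: Standard DMAP-catalysed O-acetylation of both phenols; the acetates turn the donor catechol into a weakly withdrawing group, which should make the ketone more electrophilic and the arylidene less nucleophilic for the oxidation that follows.

Step 3
Reactants: 4 (Z)-5-bromo-2-(3,4-diacetoxybenzylidene)benzofuran-3(2H)-one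
Product: 6 (Z)-7-bromo-3-(3,4-diacetoxybenzylidene)-1,4-benzodioxin-2(3H)-one, via peroxy hemiketal 5 (not isolated)
Conditions: mCPBA (3 equiv), TFA (1 equiv), CH2Cl2, 0 °C to rt, dark
Reagents that add atoms: mCPBA (3-chloroperbenzoic acid), OOC(=O)c1cccc(Cl)c1
Why: Proposed new method: acid-assisted addition of the peracid to the C-3 ketone gives peroxy hemiketal 5, and the aryl carbon C-3a then shifts from C-3 to the inner peroxide oxygen as 3-chlorobenzoate leaves, which makes the C-3a–O bond and the new O–C(=O) bond in one event. The closest known reactions are the Baeyer–Villiger oxidations of 1-indanones, chroman-4-ones and flavanones to aryl lactones and the Dakin-type oxidation of ortho-alkoxy aryl ketones, all of which move an ortho-oxygenated aryl carbon to oxygen; an aurone has not been taken through this reaction. The six-membered 1,4-benzodioxin-2-one arises not by cyclisation but by one-atom ring expansion of the five-membered furanone, helped by release of its strain. No stereocentre is formed, and the Z enol ether is carried through because the alkene takes no part. The step needs aryl migration to beat migration of the alkenyl carbon C-2 and epoxidation of the arylidene: O-1 sits ortho to C-3a and stabilises the arenium-like transition state by resonance, whereas C-2 is an sp2 carbon carrying that same electronegative oxygen, and the diacetoxyphenyl group both withholds benzylic stabilisation from a C-2 shift and leaves the ketone-conjugated alkene too electron-poor for the peracid. The bromide (meta to C-3a) and the aryl acetates are inert to mCPBA/TFA, so the ketone should be the only site open to the oxidant.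

Step 4
Reactants: 7 (R)-danshensu [(R)-3-(3,4-dihydroxyphenyl)-2-hydroxypropanoic acid]
Product: 8 (R)-5-[(2,2-dimethyl-1,3-benzodioxol-5-yl)methyl]-2,2-dimethyl-1,3-dioxolan-4-one
Conditions: Me2C(OMe)2, TsOH·H2O (cat.), acetone/toluene, reflux, Soxhlet with 4 Å molecular sieves
Reagents that add atoms: 2,2-dimethoxypropane, COC(C)(C)OC
Why: Acid-catalysed transketalisation with removal of methanol closes the alpha-hydroxy acid to the 1,3-dioxolan-4-one and the catechol to the benzodioxole in one operation, a standard protection of both functions; no bond to the stereocentre is broken, so the R configuration is kept.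

Step 5
Reactants: 8 (R)-5-[(2,2-dimethyl-1,3-benzodioxol-5-yl)methyl]-2,2-dimethyl-1,3-dioxolan-4-one
Product: 9 (R)-3-(2,2-dimethyl-1,3-benzodioxol-5-yl)-2-hydroxypropanoic acid
Conditions: LiOH·H2O, THF/H2O, 0 °C; then 1 M HCl to pH 3
Reagents that add atoms: lithium hydroxide, [Li+].[OH-]
Why: The dioxolanone is an activated, acylal-type lactone that hydroxide opens at 0 °C (saponification) with loss of acetone, while the catechol ketal is inert to base; the carboxylate formed cannot enolise, so the stereocentre is safe.

Step 6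
Reactants: 9 (R)-3-(2,2-dimethyl-1,3-benzodioxol-5-yl)-2-hydroxypropanoic acid
Product: 10 tert-butyl (R)-3-(2,2-dimethyl-1,3-benzodioxol-5-yl)-2-hydroxypropanoate
Conditions: Cl3CC(=NH)Ot-Bu, CH2Cl2/cyclohexane, rt
Reagents that add atoms: tert-butyl 2,2,2-trichloroacetimidate, CC(C)(C)OC(=N)C(Cl)(Cl)Cl
Why: tert-Butyl esterification by the trichloroacetimidate method, in which the carboxylic acid itself protonates the imidate and captures the tert-butyl cation; without an added Lewis acid the secondary alcohol should not react and the acetonide is untouched.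

Step 7
Reactants: 10 tert-butyl (R)-3-(2,2-dimethyl-1,3-benzodioxol-5-yl)-2-hydroxypropanoate; 11 acryloyl chloride
Product: 12 tert-butyl (R)-2-(acryloyloxy)-3-(2,2-dimethyl-1,3-benzodioxol-5-yl)propanoate
Conditions: i-Pr2NEt, CH2Cl2, −20 to 0 °C
Reagents that add atoms: none
Why: Schotten–Baumann-type O-acylation of the secondary alcohol by the acid chloride with a hindered amine base at low temperature, which avoids amine addition to the acrylate and leaves the alpha stereocentre unepimerised.

Step 8
Reactants: 6 (Z)-7-bromo-3-(3,4-diacetoxybenzylidene)-1,4-benzodioxin-2(3H)-one; 12 tert-butyl (R)-2-(acryloyloxy)-3-(2,2-dimethyl-1,3-benzodioxol-5-yl)propanoate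
Product: 13 tert-butyl (R)-2-{[(E)-3-[(Z)-3-(3,4-diacetoxybenzylidene)-2-oxo-2,3-dihydro-1,4-benzodioxin-7-yl]acryloyl]oxy}-3-(2,2-dimethyl-1,3-benzodioxol-5-yl)propanoate
Conditions: Pd2(dba)3 (cat.), [HP(t-Bu)3]BF4 (cat.), Cy2NMe, 1,4-dioxane, rt to 50 °C
Reagents that add atoms: none
Why: Mizoroki–Heck reaction: zerovalent palladium with the bulky electron-rich phosphine inserts into the aryl–bromine bond near room temperature, syn insertion at the terminal acrylate carbon and syn beta-hydride elimination give the E cinnamate, and the mild tertiary amine in dry dioxane should leave the aryl lactone, the acetates and the alpha-acyloxy ester stereocentre alone.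

Step 9
Reactants: 13 tert-butyl (R)-2-{[(E)-3-[(Z)-3-(3,4-diacetoxybenzylidene)-2-oxo-2,3-dihydro-1,4-benzodioxin-7-yl]acryloyl]oxy}-3-(2,2-dimethyl-1,3-benzodioxol-5-yl)propanoate
Product: 14 (Z)-2-{4-[(E)-3-{[(R)-1-tert-butoxy-3-(2,2-dimethyl-1,3-benzodioxol-5-yl)-1-oxopropan-2-yl]oxy}-3-oxoprop-1-en-1-yl]-2-hydroxyphenoxy}-3-(3,4-dihydroxyphenyl)acrylic acid
Conditions: LiOH·H2O (6 equiv), degassed THF/H2O, 0 °C, Ar; then 1 M HCl to pH 3
Reagents that add atoms: lithium hydroxide, [Li+].[OH-]
Why: Chemoselective saponification: the aryl lactone and the two aryl acetates have phenoxide leaving groups and should be cleaved by cold hydroxide much faster than the conjugated alkyl cinnamate or the hindered tert-butyl ester, so the lactone opens to the free C-3 phenol and the acrylic acid while the catechol of the arylidene arm is released; exclusion of air protects the catecholate.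

Step 10
Reactants: 14 (Z)-2-{4-[(E)-3-{[(R)-1-tert-butoxy-3-(2,2-dimethyl-1,3-benzodioxol-5-yl)-1-oxopropan-2-yl]oxy}-3-oxoprop-1-en-1-yl]-2-hydroxyphenoxy}-3-(3,4-dihydroxyphenyl)acrylic acid
Product: 15 (Z)-2-{4-[(E)-3-{[(R)-1-carboxy-2-(3,4-dihydroxyphenyl)ethyl]oxy}-3-oxoprop-1-en-1-yl]-2-hydroxyphenoxy}-3-(3,4-dihydroxyphenyl)acrylic acid (CNP0157552.2)
Conditions: TFA/H2O (9:1), 0 °C to rt
Reagents that add atoms: none
Why: Acidolysis: aqueous TFA hydrolyses the catechol isopropylidene ketal and cleaves the tert-butyl ester by loss of isobutene, with water as the cation trap; the aryl vinyl ether is captodative (its protonation is disfavoured by the adjacent carboxyl group), and the cinnamate ester and the stereocentre are not affected by acid.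

**Compound list**

1 | 5-bromobenzofuran-3(2H)-one | O=C1COc2ccc(Br)cc12 | starting material
2 | 3,4-dihydroxybenzaldehyde | O=Cc1ccc(O)c(O)c1 | starting material
3 | (Z)-5-bromo-2-(3,4-dihydroxybenzylidene)benzofuran-3(2H)-one | Brc1ccc2O/C(=C\c3ccc(O)c(O)c3)C(=O)c2c1 | intermediate
4 | (Z)-5-bromo-2-(3,4-diacetoxybenzylidene)benzofuran-3(2H)-one | Brc1ccc2O/C(=C\c3ccc(OC(C)=O)c(OC(C)=O)c3)C(=O)c2c1 | intermediate
5 | (Z)-5-bromo-2-(3,4-diacetoxybenzylidene)-3-hydroxy-2,3-dihydrobenzofuran-3-yl 3-chloroperbenzoate (peroxy hemiketal, racemic at C-3, not isolated) | Brc1ccc2O/C(=C\c3ccc(OC(C)=O)c(OC(C)=O)c3)C(O)(OOC(=O)c3cccc(Cl)c3)c2c1 | intermediate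
6 | (Z)-7-bromo-3-(3,4-diacetoxybenzylidene)-1,4-benzodioxin-2(3H)-one | Brc1ccc2O/C(=C\c3ccc(OC(C)=O)c(OC(C)=O)c3)C(=O)Oc2c1 | intermediate
7 | (R)-danshensu, (R)-3-(3,4-dihydroxyphenyl)-2-hydroxypropanoic acid | O[C@H](Cc1ccc(O)c(O)c1)C(=O)O | starting material
8 | (R)-5-[(2,2-dimethyl-1,3-benzodioxol-5-yl)methyl]-2,2-dimethyl-1,3-dioxolan-4-one | CC1(C)O[C@H](Cc2ccc3OC(C)(C)Oc3c2)C(=O)O1 | intermediate
9 | (R)-3-(2,2-dimethyl-1,3-benzodioxol-5-yl)-2-hydroxypropanoic acid | O[C@H](Cc1ccc2OC(C)(C)Oc2c1)C(=O)O | intermediate
10 | tert-butyl (R)-3-(2,2-dimethyl-1,3-benzodioxol-5-yl)-2-hydroxypropanoate | O[C@H](Cc1ccc2OC(C)(C)Oc2c1)C(=O)OC(C)(C)C | intermediate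
11 | acryloyl chloride | C=CC(=O)Cl | starting material
12 | tert-butyl (R)-2-(acryloyloxy)-3-(2,2-dimethyl-1,3-benzodioxol-5-yl)propanoate | C=CC(=O)O[C@H](Cc1ccc2OC(C)(C)Oc2c1)C(=O)OC(C)(C)C | intermediate
13 | tert-butyl (R)-2-{[(E)-3-[(Z)-3-(3,4-diacetoxybenzylidene)-2-oxo-2,3-dihydro-1,4-benzodioxin-7-yl]acryloyl]oxy}-3-(2,2-dimethyl-1,3-benzodioxol-5-yl)propanoate | O=C(/C=C/c1ccc2O/C(=C\c3ccc(OC(C)=O)c(OC(C)=O)c3)C(=O)Oc2c1)O[C@H](Cc1ccc2OC(C)(C)Oc2c1)C(=O)OC(C)(C)C | intermediate
14 | (Z)-2-{4-[(E)-3-{[(R)-1-tert-butoxy-3-(2,2-dimethyl-1,3-benzodioxol-5-yl)-1-oxopropan-2-yl]oxy}-3-oxoprop-1-en-1-yl]-2-hydroxyphenoxy}-3-(3,4-dihydroxyphenyl)acrylic acid | O=C(/C=C/c1ccc(O/C(=C\c2ccc(O)c(O)c2)C(=O)O)c(O)c1)O[C@H](Cc1ccc2OC(C)(C)Oc2c1)C(=O)OC(C)(C)C | intermediate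
15 | (Z)-2-{4-[(E)-3-{[(R)-1-carboxy-2-(3,4-dihydroxyphenyl)ethyl]oxy}-3-oxoprop-1-en-1-yl]-2-hydroxyphenoxy}-3-(3,4-dihydroxyphenyl)acrylic acid (CNP0157552.2) | O=C(/C=C/c1ccc(O/C(=C\c2ccc(O)c(O)c2)C(=O)O)c(O)c1)O[C@H](Cc1ccc(O)c(O)c1)C(=O)O | target

**Step count**

Total: 10 steps. Longest linear sequence: 7 steps (steps 4 to 10, from (R)-danshensu); the aurone branch runs through 6 (steps 1 to 3 and 8 to 10).

**Steps most likely to fail**

1. Step 3 (ring expansion). The alkenyl carbon C-2 may migrate in place of C-3a, the peracid may epoxidise the arylidene, or the doubly conjugated ketone may not take up the peracid at all. The fallback uses known chemistry only: the ring-B C–O bond is made by a Dakin-type oxidation of an aldehyde and the enol ether by a Perkin condensation. It sets out from aldehyde 2 and returns at 14. Commercial 5-bromo-2-hydroxybenzaldehyde is alkylated with methyl bromoacetate (K2CO3, DMF, Williamson etherification) to methyl 2-(4-bromo-2-formylphenoxy)acetate F1. mCPBA in CH2Cl2 converts this ortho-alkoxy aldehyde into the aryl formate methyl 2-[4-bromo-2-(formyloxy)phenoxy]acetate F2, and aqueous LiOH cleaves formate and methyl ester to 2-(4-bromo-2-hydroxyphenoxy)acetic acid F3. Perkin condensation of F3 with 2 in Ac2O/Et3N at about 100 °C acetylates all three phenols in the same pot and places the aryl group trans to the carboxyl group; it should give (Z)-2-(2-acetoxy-4-bromophenoxy)-3-(3,4-diacetoxyphenyl)acrylic acid F4. Heck coupling of F4 with acrylate 12 (Pd(OAc)2, P(o-tol)3, Et3N, DMF, 80 °C) would give (Z)-2-{2-acetoxy-4-[(E)-3-{[(R)-1-tert-butoxy-3-(2,2-dimethyl-1,3-benzodioxol-5-yl)-1-oxopropan-2-yl]oxy}-3-oxoprop-1-en-1-yl]phenoxy}-3-(3,4-diacetoxyphenyl)acrylic acid F5. The hydroxide treatment of step 9 then removes its three acetates and reaches 14.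

2. Step 8 (Heck coupling on the lactone). The aryl lactone or an acetate may be opened by the amine or by adventitious water during the coupling, or oxidative addition into the oxygen-substituted aryl bromide may be slow. In the fallback the cross-coupling is moved ahead of the ring expansion; it sets out from aurone 4 and acrylate 12 and returns at 13. Heck reaction of the robust aurone bromide 4 with 12 (Pd(OAc)2, P(o-tol)3, Et3N, DMF, 90 °C) should give tert-butyl (R)-2-{[(E)-3-[(Z)-2-(3,4-diacetoxybenzylidene)-3-oxo-2,3-dihydrobenzofuran-5-yl]acryloyl]oxy}-3-(2,2-dimethyl-1,3-benzodioxol-5-yl)propanoate F6. The oxygen insertion of step 3 is then run on F6 with mCPBA buffered by Na2HPO4 in place of TFA, because the acetonide and the tert-butyl ester do not tolerate the acid; this leads to 13.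

3. Step 9 (selective saponification). Hydroxide may also attack the cinnamate ester, the carbon alpha to the tert-butyl ester may epimerise, and the catecholate may be oxidised by air. In the fallback the two end-game steps are exchanged; it sets out from 13 and returns at 15. TFA/H2O on 13 first removes the acetonide and the tert-butyl ester and should give (R)-2-{[(E)-3-[(Z)-3-(3,4-diacetoxybenzylidene)-2-oxo-2,3-dihydro-1,4-benzodioxin-7-yl]acryloyl]oxy}-3-(3,4-dihydroxyphenyl)propanoic acid F7; any lactone that opens at this stage is already on the way to the target. The aryl esters of F7 are then cleaved with degassed dilute aqueous LiOH at 0 °C under argon, followed by acidification. In F7 the cinnamate ester sits next to a carboxylate, whose charge repels hydroxide and whose alpha carbon can no longer be deprotonated, so over-hydrolysis and epimerisation should both be suppressed.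

**Further compounds**

F1 | step 3 | methyl 2-(4-bromo-2-formylphenoxy)acetate | COC(=O)COc1ccc(Br)cc1C=O
F2 | step 3 | methyl 2-[4-bromo-2-(formyloxy)phenoxy]acetate | COC(=O)COc1ccc(Br)cc1OC=O
F3 | step 3 | 2-(4-bromo-2-hydroxyphenoxy)acetic acid | OC(=O)COc1ccc(Br)cc1O
F4 | step 3 | (Z)-2-(2-acetoxy-4-bromophenoxy)-3-(3,4-diacetoxyphenyl)acrylic acid | CC(=O)Oc1cc(Br)ccc1O/C(=C\c1ccc(OC(C)=O)c(OC(C)=O)c1)C(=O)O
F5 | step 3 | (Z)-2-{2-acetoxy-4-[(E)-3-{[(R)-1-tert-butoxy-3-(2,2-dimethyl-1,3-benzodioxol-5-yl)-1-oxopropan-2-yl]oxy}-3-oxoprop-1-en-1-yl]phenoxy}-3-(3,4-diacetoxyphenyl)acrylic acid | O=C(/C=C/c1ccc(O/C(=C\c2ccc(OC(C)=O)c(OC(C)=O)c2)C(=O)O)c(OC(C)=O)c1)O[C@H](Cc1ccc2OC(C)(C)Oc2c1)C(=O)OC(C)(C)C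
F6 | step 8 | tert-butyl (R)-2-{[(E)-3-[(Z)-2-(3,4-diacetoxybenzylidene)-3-oxo-2,3-dihydrobenzofuran-5-yl]acryloyl]oxy}-3-(2,2-dimethyl-1,3-benzodioxol-5-yl)propanoate | O=C(/C=C/c1ccc2O/C(=C\c3ccc(OC(C)=O)c(OC(C)=O)c3)C(=O)c2c1)O[C@H](Cc1ccc2OC(C)(C)Oc2c1)C(=O)OC(C)(C)C
F7 | step 9 | (R)-2-{[(E)-3-[(Z)-3-(3,4-diacetoxybenzylidene)-2-oxo-2,3-dihydro-1,4-benzodioxin-7-yl]acryloyl]oxy}-3-(3,4-dihydroxyphenyl)propanoic acid | O=C(/C=C/c1ccc2O/C(=C\c3ccc(OC(C)=O)c(OC(C)=O)c3)C(=O)Oc2c1)O[C@H](Cc1ccc(O)c(O)c1)C(=O)O
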